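**Assumptions.** Compounds 1 (made industrially in one step from cellulose-derived levoglucosenone) and 2 are taken as catalogue items. Chain labels used throughout: C1 = ArCH(OH), C2 = ring OCH, C3 = ring ArCH, C4 = ring CHOH, C5 = ring OCH2.

## Retrosynthetic overview
1. The all-cis oxolane (C2/C3/C4) is the same object as a trans,trans-substituted γ-butyrolactone (C1–C4 plus O4), seen from the other ring of bicyclic lactone 5. C3 and C2 are therefore set where the wanted isomer is the sterically favoured one.
2. Target ⇒ debenzylation ⇒ chelate-controlled reduction of 2-aroyl-oxolane 6 ⇒ ArLi opening of 5. This forms C1–Ar, breaks the lactone ring and leaves the oxolane.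
3. 5 ⇒ enolate hydroxylation anti to the C3 aryl (C2–O), then transannular Williamson closure onto C5–OTs (oxolane ring).
4. trans-Lactone 3 ⇒ visible-light Ni/photoredox reductive conjugate arylation of (S)-butenolide 1 with ArBr 2. This is the key C3–Ar bond, formed anti to CH2OH.
5. Ring order: butenolide ring bought, oxolane closed in step 3, lactone opened in step 4. The single bought centre C4 relays to C3, then C2, then C1.

## Route

**Step 1**
Reactants: 1, (S)-5-(hydroxymethyl)furan-2(5H)-one; 2, 1-(benzyloxy)-4-bromo-2-methoxybenzene (1.5 equiv)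
Product: 3, (4R,5S)-4-[4-(benzyloxy)-3-methoxyphenyl]-5-(hydroxymethyl)oxolan-2-one (aryl trans to CH2OH)
Conditions: NiBr2·dme (10 mol %), dtbbpy (12 mol %), 4CzIPN (2 mol %), Hantzsch ester (1.5 equiv), H2O (5 equiv), DMA, 450 nm LEDs, 25 °C
Reagents that add atoms: 2 (delivers the aryl group), COc1cc(Br)ccc1OCc1ccccc1
Why: Proposed new method: visible-light Ni/photoredox reductive 1,4-arylation of an unprotected γ-substituted butenolide, not yet shown for α,β-unsaturated lactones; 4CzIPN* is reductively quenched by the Hantzsch ester and 4CzIPN•− (about −1.2 V) returns Ni(II) to Ni(0); oxidative addition of 2 gives Ar–Ni, which binds C2=C3 on the face opposite the C4 CH2OH group and inserts syn, putting aryl on C3 and Ni on C2 as an oxa-π-allyl enolate; the ring holds the only β-H (C3–H) anti to Ni, so Heck-type β-hydride loss is blocked and protonolysis (H2O/HE•+) releases 3; C3 (R) is thus set by the bought C4 centre, trans as in cuprate and Rh additions to 5-substituted butenolides; closest known reaction types are Ni-catalysed reductive conjugate addition of aryl halides to enones/acrylates (Mn, Zn or cathode as reductant) and Ni/photoredox cross-electrophile coupling.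

**Step 2**
Reactants: 3
Product: 4, [(2S,3R)-3-[4-(benzyloxy)-3-methoxyphenyl]-5-oxooxolan-2-yl]methyl 4-methylbenzenesulfonate
Conditions: TsCl, Et3N, DMAP (cat.), CH2Cl2, 0 °C → rt
Reagents that add atoms: p-toluenesulfonyl chloride, Cc1ccc(cc1)S(=O)(=O)Cl
Why: Sulfonylation of the only free (primary) hydroxyl makes C5 the electrophile for ring closure and touches no stereocentre.

**Step 3**
Reactants: 4
Product: 5, (1S,4S,7R)-7-[4-(benzyloxy)-3-methoxyphenyl]-2,5-dioxabicyclo[2.2.1]heptan-3-one
Conditions: KHMDS, THF (0.02 M), −78 °C; (±)-3-phenyl-2-(phenylsulfonyl)oxaziridine, −78 °C; then 18-crown-6, → 23 °C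
Reagents that add atoms: 3-phenyl-2-(phenylsulfonyl)-1,2-oxaziridine (adds O), O=S(=O)(c1ccccc1)N1OC1c1ccccc1
Why: Davis enolate hydroxylation then intramolecular Williamson etherification in one flask, in which the enolate is oxygenated anti to the adjacent C3 aryl (sets C2, S), so the new alkoxide sits cis to CH2OTs and displaces tosylate 5-exo-tet (the closure used for 2′-O,4′-C-methylene-bridged nucleosides), and only this C2 epimer can cyclise.

**Step 4**
Reactants: 5; 2 (1.05 equiv, as its aryllithium)
Product: 7, (3S,4R,5S)-4-[4-(benzyloxy)-3-methoxyphenyl]-5-{(R)-[4-(benzyloxy)-3-methoxyphenyl](hydroxy)methyl}oxolan-3-ol, formed via ketone 6, [4-(benzyloxy)-3-methoxyphenyl]{(2S,3R,4S)-3-[4-(benzyloxy)-3-methoxyphenyl]-4-hydroxyoxolan-2-yl}methanone (not isolated)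
Conditions: 2, n-BuLi, THF/Et2O, −78 °C; added slowly to 5, −78 °C; then Zn(BH4)2 (Et2O), −78 → −20 °C; aq. NH4Cl
Reagents that add atoms: 2 (delivers the aryl group), COc1cc(Br)ccc1OCc1ccccc1
Why: Organolithium acyl substitution on the strained lactone gives 6 (slow inverse addition, a hindered electron-rich ketone, and Zn(II) turning residual ArLi into inert ArZn all suppress double addition), then Cram-chelate reduction with Zn2+ tying C1=O to ring O1 so that hydride enters from the C2–H side, away from the cis C3 aryl, giving the (R)-carbinol (erythro) without isolating the epimerisable ketone.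

**Step 5**
Reactants: 7
Product: 8, target
Conditions: H2 (1 atm), 10 % Pd/C, EtOAc/EtOH, NaHCO3 (trace), rt
Reagents that add atoms: none
Why: Neutral hydrogenolysis of the two aryl benzyl ethers is much faster than cleavage of the secondary benzylic alcohol or the ring C–O bonds, and no stereocentre is affected.

## Compound list
1 | (S)-5-(hydroxymethyl)furan-2(5H)-one | OC[C@H]1OC(=O)C=C1 | starting material
2 | 1-(benzyloxy)-4-bromo-2-methoxybenzene | COc1cc(Br)ccc1OCc1ccccc1 | starting material
3 | (4R,5S)-4-[4-(benzyloxy)-3-methoxyphenyl]-5-(hydroxymethyl)oxolan-2-one | O=C1C[C@H](c2ccc(OCc3ccccc3)c(OC)c2)[C@@H](CO)O1 | intermediate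
4 | [(2S,3R)-3-[4-(benzyloxy)-3-methoxyphenyl]-5-oxooxolan-2-yl]methyl tosylate | O=C1C[C@H](c2ccc(OCc3ccccc3)c(OC)c2)[C@@H](COS(=O)(=O)c2ccc(C)cc2)O1 | intermediate
5 | (1S,4S,7R)-7-[4-(benzyloxy)-3-methoxyphenyl]-2,5-dioxabicyclo[2.2.1]heptan-3-one | O=C1O[C@@H]2CO[C@H]1[C@@H]2c1ccc(OCc2ccccc2)c(OC)c1 | intermediate
6 | [4-(benzyloxy)-3-methoxyphenyl]{(2S,3R,4S)-3-[4-(benzyloxy)-3-methoxyphenyl]-4-hydroxyoxolan-2-yl}methanone | COc1cc([C@H]2[C@@H](C(=O)c3ccc(OCc4ccccc4)c(OC)c3)OC[C@H]2O)ccc1OCc1ccccc1 | intermediate (not isolated)
7 | O,O′-dibenzyl derivative of the target, (3S,4R,5S,αR) | COc1cc([C@H]2[C@@H]([C@H](O)c3ccc(OCc4ccccc4)c(OC)c3)OC[C@H]2O)ccc1OCc1ccccc1 | intermediate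
8 | (3S,4R,5S)-5-[(R)-hydroxy(4-hydroxy-3-methoxyphenyl)methyl]-4-(4-hydroxy-3-methoxyphenyl)oxolan-3-ol | COc1cc([C@H]2[C@@H]([C@H](O)c3ccc(O)c(OC)c3)OC[C@H]2O)ccc1O | target

## Summary
Total steps: 5. Longest linear sequence: 5.

Steps most likely to fail:
1. **Step 1 (proposed new step).** The risks are ArBr hydrodehalogenation or homocoupling, reduction of the butenolide, and sluggish insertion into a lactone acceptor.
   - Fallback (known chemistry): switch from the reductive cross-electrophile manifold to an organoboron nucleophile. Use achiral Rh(I)-catalysed Hayashi–Miyaura 1,4-addition of 4-(benzyloxy)-3-methoxyphenylboronic acid to unprotected 1 ([Rh(cod)Cl]2, KOH, dioxane/H2O). This reaction type gives trans adducts on δ-hydroxy-γ-butenolides.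
   - Also known: the cathodic Ni-catalysed conjugate addition of ArBr to activated olefins.
2. **Step 3 (hydroxylation plus transannular closure).** The α-alkoxide may add to the sulfonimine by-product or oligomerise the strained product instead of closing.
   - Fallback: close the oxolane last. Hydroxylate 3 by Rubottom oxidation of its silyl ketene acetal, add ArLi, and reduce the α-hydroxy ketone under Zn chelation. Then cyclise the acyclic 1,2,4,5-tetraol by selective primary sulfonylation (2,5-anhydroalditol-type C2–OH → C5 closure).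
3. **Step 4 (mono-addition and C1 control).** The risks are double addition, C2 epimerisation of 6, or the (S)-carbinol.
   - Fallback: open 5 to the Weinreb amide (MeNHOMe·HCl, i-PrMgCl), silylate C4–OH, add ArMgBr to reach an isolable ketone, and reduce it separately (Zn(BH4)2, Et2O).
   - If the wrong epimer dominates, invert C1 by Mitsunobu esterification and hydrolysis.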